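## Analysis of the target

The target is a bisabolane-type triester. It has one carbocycle (C1–C6) cis-fused to an oxirane at C3/C4, with the methyl group on C3. At C6 it carries the chain C7(=C14H2)–C8–C9H2–C10/C11, which ends in a gem-dimethyl oxirane. C1, C2 and C8 bear (Z)-2-methylbut-2-enoyl (angeloyl) esters.

There are seven stereocentres: 1R, 2S, 3S, 4S and 6R in the ring, 8S and 10R in the chain. The C2 ester and the C6 chain lie on one face of the ring and the C1 ester on the other (C1/C2 trans, C1/C6 trans, an all-equatorial array). The ring oxirane oxygen sits on the face of the C1 ester, anti to C2–O and to the chain. C8 and C10 are insulated from the ring and from each other by C7 and C9, so neither can be relayed from the ring.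

The sensitive groups are the three angelates (which isomerise to tiglates under acid, base or nucleophilic catalysis), the two acid-labile trisubstituted oxiranes flanked by acyloxy groups, and the allylic C8 ester next to the 1,1-disubstituted alkene. The difficulties are the contiguous C1–C4 oxygenation with an anti epoxy-ester relationship, the choice of two out of six C=C bonds for epoxidation, and the attachment of three angelates without Z→E isomerisation.

The strategy rests on one feature. If the ring oxirane is taken back to C3=C4 and C2 is raised to a ketone, the ring is a 6-oxy-2-methyl-5-acylcyclohex-2-enone (C2=O, C3=C4, oxygen on C1, C7 as a carboxyl carbon on C6). Its C3=C4 bond is an aldol-condensation bond. Its C1–C6 bond joins an oxygenated, doubly activated carbon to the β-carbon of a 4-oxobut-2-enoate.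

## Retrosynthetic reasoning

**Oxiranes (24 ⇒ 23 ⇒ 22).** The two oxirane oxygens are removed first, the ring one (C3–O/C4–O) before the chain one (C10–O/C11–O). They are introduced last because trisubstituted oxiranes would not survive the organometallic, Lewis-acidic and fluoride steps, and a free C2 alkoxide beside a C3/C4 oxirane invites epoxide migration. Forward, two of six C=C bonds must be chosen, each on a defined face. The enoate double bonds and the 1,1-disubstituted C7=C14 are poor partners for an electrophilic dioxirane. The two trisubstituted alkenes are told apart by rate (C10=C11 first). Each face is chosen by the handedness of a chiral ketone catalyst, because C10 is remote from every stereocentre and the ring alkene has only a weak bias of its own.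

**Esters (22 ⇒ 21).** The three acyl C–O bonds at C1, C2 and C8 are cut together. The angelates are placed late because they would not survive hydride, Grignard or amide-base steps, and at the alkene stage so that no oxirane is exposed to the acylation. The forward step must acylate the hindered allylic C2 hydroxyl without Z→E isomerisation.

**Protecting groups (21 ⇒ 20 ⇒ 19).** The C2–O–Si and C1–O–CH2Ar bonds are cut. Both groups come off without reduction (fluoride, quinone oxidation), which is why the C1 oxygen is carried as a 2-naphthylmethyl ether and not as a plain benzyl ether.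

**C7–C8 bond (19 ⇒ 18 ⇒ 17 ⇒ 14 + 16).** The cut between the alkenyl carbon C7 and the carbinol carbon C8 separates the ring from the C8–C13 chain. It is the one C–C bond that an alkenyl metal and an aldehyde can form, and it leaves the 1,1-disubstituted alkene to come from an enol triflate. The ring cannot be expected to control C8, so the coupling product 17 is oxidised to enone 18 and the configuration is set by a catalyst-controlled reduction to 19. Aldehyde 16 comes from alcohol 15 by oxidation.

**C7 oxidation level (14 ⇒ 13 ⇒ 12 ⇒ 11).** The C7–C14 bond is cut: the triflate 14 is the kinetic enol derivative of methyl ketone 13, which comes from the C7 ester 11 through amide 12. The forward steps must not enolise C6, whose enolate could expel the C1 ether.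

**C2 carbinol (11 ⇒ 10 ⇒ 9).** The C2–H bond is cut back to the enone carbonyl of 9. The half-chair with C1–O and the C6 ester equatorial should direct axial hydride delivery, giving the 2,6-cis, 1,2-trans alcohol 10.

**Ring (9 ⇒ 8 ⇒ 7 ⇒ 5 + 6).** C3=C4 is opened as an aldol condensation and C1–C6 as a conjugate addition, with a tert-butoxycarbonyl group restored on C1. This is the only pair of cuts that divides the ring into two small achiral pieces, each of which activates the bond formed by the other. C6 arises at the β-carbon of an iminium ion and can be set by an amine catalyst. C1 needs no control because it becomes epimerisable once the ester is lost.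

**Donor (5 ⇒ 3 + 4; 3 ⇒ 1 + 2).** The acyl C–C bond of 5 is cut to ester 3 and acid chloride 4, and the ether C–O bond of 3 to alcohol 1 and bromo ester 2.

## Alternatives that were turned down

**Alternative 1:** The ring is left open and C1/C2 are taken from tartaric acid as a trans-dioxolane. The key step forms C5–C6 and C7=C14 on the dioxolane enone A1. An allyl cuprate (made with CuBr·SMe2, in the presence of Me3SiCl) adds to C6. The resulting enol silane is then aminomethylated with a dimethyl(methylidene)ammonium salt, quaternised and eliminated, to give the α-methylene ketone A2. A later ring-closing metathesis between the isopropenyl and allyl groups would form C3=C4.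
- For: C1 and C2 come from the chiral pool, so their relative and absolute configuration is certain. The carbonyl of A1 becomes C8, and C14 is installed in the same flask, with no triflate, coupling or re-oxidation. On both points it is stronger than the chosen route.
- Against: C6 depends on acyclic 1,2-induction from the dioxolane, whose sense and level on a ketone are hard to predict. A1 and A2 are skipped dienones with an acidic C9 methylene. The metathesis must join a 1,1-disubstituted alkene to the allyl group in the presence of an α-methylene ketone and a prenyl group, and a seven-membered ring through C10 can compete. Differentiating the two ends of tartrate adds steps.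
- Comparison: the chosen route offers a ring closure whose regiochemistry is fixed by the aldol, C6 set by a catalyst with close precedent, and a shorter path to the ring.

**Alternative 2:** C1–C6 and C4–C5 are cut as a Diels–Alder reaction of 3-methylfuran A3 with the hydroxy vinyl ketone A4. The dienophile is held in two-point fashion by Cu(SbF6)2 with a tert-butyl-bis(oxazoline) ligand (divalent copper). The endo adduct is the oxabicycle A5, whose bridging oxygen becomes the C1 oxygen. A strain-releasing SN2′-type opening would then place an oxygen at C2 and move the alkene to C3=C4.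
- For: this is the most convergent plan. All ring carbons, C7 and the complete C8–C13 chain with the C8 stereocentre are assembled in one step, and the bridge opening delivers the C1-O/C2-O trans pattern and the C3=C4 alkene together. In step count it is clearly ahead of the chosen route.
- Against: furan cycloadditions are reversible and drift to exo adducts. The 3-methyl group gives only weak regiocontrol, and the catalyst must override the existing C8 centre of A4. A5 is a β-alkoxy ketone, and enolisation toward C6 opens the bridge and leads on to an aromatic ring. The C7 ketone must still be methylenated beside the epimerisable C6.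
- Comparison: the chosen route offers irreversible C–C bond formation, no regiochemical question and intermediates that cannot aromatise once C2 is reduced.

**Alternative 3:** C2–C3 is cut, and the ring is closed late by an intramolecular Nozaki–Hiyama–Kishi reaction of the (Z)-iodoalkene aldehyde A6 with CrCl2 (divalent chromium) and catalytic NiCl2. The product is the cyclohexenol A7 with a free C2 hydroxyl.
- For: the coupling is mild, the trisubstituted ring alkene arrives with its geometry fixed by the iodide, and the complete side chain with C7=C14 and C8 is already in place. The triflate/coupling/oxidation/reduction sequence on the ring is avoided. On that point it is as strong as or stronger than the chosen route.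
- Against: A6 needs C1, C6 and C8 set in an open chain, plus a (Z)-2-iodoalkene. Its α-silyloxy aldehyde is epimerisable. The C2 configuration would depend on the balance of Felkin and chelation effects in the ring-forming transition state. The linear sequence to A6 is long.
- Comparison: the chosen route closes the ring in the third step from achiral materials and sets C2 on a conformationally biased cyclohexenone.

Key step: step 3

Remark on the chemistry: the C1 oxygen is carried as a 2-naphthylmethyl (NAP) ether, which behaves like a benzyl ether toward acid but can be removed with DDQ in the presence of the alkenes. Keto ester 5 is used as the racemate because its stereocentre is lost in step 3. The (R)-configured amine catalyst is the one that leads to the 6R series.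

## Route

Step 1
Reactants: 1 naphthalen-2-ylmethanol; 2 tert-butyl bromoacetate
Product: 3 tert-butyl 2-(naphthalen-2-ylmethoxy)acetate
Conditions: NaH, THF, 0 °C; then 2, Bu4NI (cat.), 0 °C → rt
Reagents that add atoms: none
Why: Williamson etherification; the sodium alkoxide of 1 displaces bromide from the α-bromo ester by SN2, and the tert-butyl ester resists transesterification.

Step 2
Reactants: 3 tert-butyl 2-(naphthalen-2-ylmethoxy)acetate; 4 propanoyl chloride
Product: 5 tert-butyl 2-(naphthalen-2-ylmethoxy)-3-oxopentanoate (racemic)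
Conditions: LiN(SiMe3)2 (2.1 equiv), THF, −78 °C; then 4, −78 °C; AcOH quench
Reagents that add atoms: none
Why: Crossed Claisen-type C-acylation of the lithium glycolate enolate by the acid chloride; the second equivalent of base deprotonates the more acidic product and so prevents proton transfer and double acylation.

Step 3
Reactants: 5 tert-butyl 2-(naphthalen-2-ylmethoxy)-3-oxopentanoate; 6 ethyl (E)-4-oxobut-2-enoate
Product: 9 ethyl (1S,6R)-4-methyl-6-(naphthalen-2-ylmethoxy)-5-oxocyclohex-3-ene-1-carboxylate, via Michael adduct 7 (not isolated), via cyclohexenone tert-butyl ester 8 (not isolated)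
Conditions: (R)-2-{bis[3,5-bis(trifluoromethyl)phenyl][(trimethylsilyl)oxy]methyl}pyrrolidine (10 mol%), PhCO2H (10 mol%), toluene, 0 °C → rt; then TsOH·H2O (0.3 equiv), toluene, 80 °C
Reagents that add atoms: none
Why: The amine condenses with the aldehyde of 6 to an E-configured, s-trans iminium ion, and the enol of 5 adds through its oxygenated carbon to the ester-bearing β-carbon (C1–C6), giving aldehyde 7 after hydrolysis of the enamine. The closest known reaction type is the diarylprolinol silyl ether-catalysed Michael addition of β-keto esters to enals followed by acid-mediated aldol condensation and decarboxylation to 5-substituted 2-alkylcyclohex-2-enones. The sulfonic acid then enolises the ethyl ketone toward C3, which attacks the C4 aldehyde in a 6-(enolendo)-exo-trig aldol, and dehydration gives the conjugated C3=C4 bond of 8. Acidolysis of the tert-butyl ester and decarboxylation of the β-keto acid through its dienol leave C1 as a CH(OR) group. C6 is set by the catalyst: the diarylsilyloxymethyl group of the (R)-amine covers the Si face of the β-carbon, so the donor adds to the Re face and the ester carbon of 9 becomes S (6R in the target, where C7 no longer outranks C1). C1 is set thermodynamically, because the α-alkoxy ketone position epimerises under the acid and settles trans to the C6 ester with both groups equatorial. The step needs attack at the carbon β to the aldehyde and not β to the ester, which the iminium activation secures, and a single aldol mode, which is secured because enolisation toward C3 is the only one that can close a six-membered ring. The benzyl-type NAP ether should tolerate the catalytic sulfonic acid, which a 4-methoxybenzyl ether would not.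

Step 4
Reactants: 9 ethyl (1S,6R)-4-methyl-6-(naphthalen-2-ylmethoxy)-5-oxocyclohex-3-ene-1-carboxylate
Product: 10 ethyl (1S,5R,6R)-5-hydroxy-4-methyl-6-(naphthalen-2-ylmethoxy)cyclohex-3-ene-1-carboxylate
Conditions: NaBH4, CeCl3·7H2O, MeOH, −78 °C
Reagents that add atoms: none
Why: Luche 1,2-reduction; hydride enters axially on the half-chair that holds the C1 ether and the C6 ester equatorial (anti to the C6 ester, also the open face of a cerium chelate between the C2 and C1 oxygens), so the new C2 hydroxyl is equatorial, trans to C1–O and cis to the C6 carboxylate, as in the reduction of 5-substituted 2-methylcyclohex-2-enones to their cis-alcohols. The short, cold reaction limits base-induced loss of the C1 ether.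

Step 5
Reactants: 10 ethyl (1S,5R,6R)-5-hydroxy-4-methyl-6-(naphthalen-2-ylmethoxy)cyclohex-3-ene-1-carboxylate
Product: 11 ethyl (1S,5R,6R)-5-[(tert-butyldimethylsilyl)oxy]-4-methyl-6-(naphthalen-2-ylmethoxy)cyclohex-3-ene-1-carboxylate
Conditions: TBSOTf, 2,6-lutidine, CH2Cl2, −78 → 0 °C
Reagents that add atoms: tert-butyldimethylsilyl trifluoromethanesulfonate, CC(C)(C)[Si](C)(C)OS(=O)(=O)C(F)(F)F
Why: Silylation of a hindered secondary allylic alcohol with a silyl triflate and a hindered pyridine base, which is too weak a base to eliminate the β-alkoxy ester.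

Step 6
Reactants: 11 ethyl (1S,5R,6R)-5-[(tert-butyldimethylsilyl)oxy]-4-methyl-6-(naphthalen-2-ylmethoxy)cyclohex-3-ene-1-carboxylate
Product: 12 (1S,5R,6R)-5-[(tert-butyldimethylsilyl)oxy]-N-methoxy-N,4-dimethyl-6-(naphthalen-2-ylmethoxy)cyclohex-3-ene-1-carboxamide
Conditions: MeNH(OMe)·HCl, iPrMgCl, THF, −20 → 0 °C
Reagents that add atoms: N,O-dimethylhydroxylamine hydrochloride, CNOC.Cl
Why: Weinreb amide formation by aminolysis of the ester with the chloromagnesium amide; this amide is a poor base at low temperature, so C6 and the β-ether should be preserved.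

Step 7
Reactants: 12 (1S,5R,6R)-5-[(tert-butyldimethylsilyl)oxy]-N-methoxy-N,4-dimethyl-6-(naphthalen-2-ylmethoxy)cyclohex-3-ene-1-carboxamide
Product: 13 1-[(1S,5R,6R)-5-[(tert-butyldimethylsilyl)oxy]-4-methyl-6-(naphthalen-2-ylmethoxy)cyclohex-3-en-1-yl]ethan-1-one
Conditions: MeMgBr, THF, −20 → 0 °C; aq. NH4Cl
Reagents that add atoms: methylmagnesium bromide, C[Mg]Br
Why: Weinreb ketone synthesis; the chelated tetrahedral intermediate stops the addition at the ketone and keeps C6 from enolising.

Step 8
Reactants: 13 1-[(1S,5R,6R)-5-[(tert-butyldimethylsilyl)oxy]-4-methyl-6-(naphthalen-2-ylmethoxy)cyclohex-3-en-1-yl]ethan-1-one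
Product: 14 1-[(1S,5R,6R)-5-[(tert-butyldimethylsilyl)oxy]-4-methyl-6-(naphthalen-2-ylmethoxy)cyclohex-3-en-1-yl]ethenyl trifluoromethanesulfonate
Conditions: KN(SiMe3)2, THF, −78 °C; then PhNTf2, −78 → 0 °C
Reagents that add atoms: N-phenylbis(trifluoromethanesulfonimide), O=S(=O)(N(c1ccccc1)S(=O)(=O)C(F)(F)F)C(F)(F)F
Why: Kinetic deprotonation of the methyl ketone at the unhindered methyl group (not at the C6 methine, whose enolate could expel the C1 ether), followed by O-triflation, gives the 1,1-disubstituted alkenyl triflate and fixes C14.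

Step 9
Reactants: 15 4-methylpent-3-en-1-ol
Product: 16 4-methylpent-3-enal
Conditions: Dess–Martin periodinane, NaHCO3, CH2Cl2, 0 °C; filtered and used at once
Reagents that add atoms: none
Why: Dess–Martin oxidation under bicarbonate buffer stops at the aldehyde and avoids the acid or base that would move the β,γ-alkene into conjugation.

Step 10
Reactants: 14 1-[(1S,5R,6R)-5-[(tert-butyldimethylsilyl)oxy]-4-methyl-6-(naphthalen-2-ylmethoxy)cyclohex-3-en-1-yl]ethenyl trifluoromethanesulfonate; 16 4-methylpent-3-enal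
Product: 17 2-[(1R,5R,6R)-5-[(tert-butyldimethylsilyl)oxy]-4-methyl-6-(naphthalen-2-ylmethoxy)cyclohex-3-en-1-yl]-6-methylhepta-1,5-dien-3-ol (both C3 epimers)
Conditions: CrCl2 (6 equiv), NiCl2 (2 mol%), degassed DMF, rt
Reagents that add atoms: none
Why: Nozaki–Hiyama–Kishi coupling; zerovalent nickel inserts into the C7–OTf bond, transmetallation gives an alkenyl species of trivalent chromium, and this non-basic nucleophile adds to the enolisable aldehyde to form C7–C8. Little induction from C6 is expected, so both C8 epimers are carried on.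

Step 11
Reactants: 17 2-[(1R,5R,6R)-5-[(tert-butyldimethylsilyl)oxy]-4-methyl-6-(naphthalen-2-ylmethoxy)cyclohex-3-en-1-yl]-6-methylhepta-1,5-dien-3-ol
Product: 18 2-[(1R,5R,6R)-5-[(tert-butyldimethylsilyl)oxy]-4-methyl-6-(naphthalen-2-ylmethoxy)cyclohex-3-en-1-yl]-6-methylhepta-1,5-dien-3-one
Conditions: Dess–Martin periodinane, NaHCO3, CH2Cl2, 0 °C
Reagents that add atoms: none
Why: Dess–Martin oxidation converges both carbinol epimers on one enone; the buffer keeps the C9 methylene, which lies between the carbonyl and the alkene, from isomerising into conjugation.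

Step 12
Reactants: 18 2-[(1R,5R,6R)-5-[(tert-butyldimethylsilyl)oxy]-4-methyl-6-(naphthalen-2-ylmethoxy)cyclohex-3-en-1-yl]-6-methylhepta-1,5-dien-3-one
Product: 19 (3S)-2-[(1R,5R,6R)-5-[(tert-butyldimethylsilyl)oxy]-4-methyl-6-(naphthalen-2-ylmethoxy)cyclohex-3-en-1-yl]-6-methylhepta-1,5-dien-3-ol
Conditions: (R)-2-methyl-CBS-oxazaborolidine (1.0 equiv), catecholborane, toluene, −78 °C
Reagents that add atoms: none
Why: Corey–Bakshi–Shibata reduction; the ketone binds the ring boron anti to the larger, α-branched alkenyl group and hydride is delivered within the complex, so the (R)-catalyst should give the (S)-carbinol (the mirror image of the (S)-catalyst/aryl methyl ketone → (R)-alcohol case). Catecholborane at −78 °C avoids hydroboration of the alkenes and conjugate reduction.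

Step 13
Reactants: 19 (3S)-2-[(1R,5R,6R)-5-[(tert-butyldimethylsilyl)oxy]-4-methyl-6-(naphthalen-2-ylmethoxy)cyclohex-3-en-1-yl]-6-methylhepta-1,5-dien-3-ol
Product: 20 (1R,2R,6R)-2-[(tert-butyldimethylsilyl)oxy]-6-[(3S)-3-hydroxy-6-methylhepta-1,5-dien-2-yl]-3-methylcyclohex-3-en-1-ol
Conditions: DDQ (1.5 equiv), CH2Cl2/pH 7 phosphate buffer, 0 °C
Reagents that add atoms: none
Why: Oxidative cleavage of the 2-naphthylmethyl ether (hydride abstraction from the arylmethyl carbon, then hydrolysis of the oxocarbenium ion); isolated alkenes, the silyl ether and a non-activated allylic alcohol should react much more slowly.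

Step 14
Reactants: 20 (1R,2R,6R)-2-[(tert-butyldimethylsilyl)oxy]-6-[(3S)-3-hydroxy-6-methylhepta-1,5-dien-2-yl]-3-methylcyclohex-3-en-1-ol
Product: 21 (1R,2R,6R)-6-[(3S)-3-hydroxy-6-methylhepta-1,5-dien-2-yl]-3-methylcyclohex-3-ene-1,2-diol
Conditions: Bu4NF, THF, 0 °C → rt
Reagents that add atoms: none
Why: Fluoride-mediated cleavage of the silyl ether; no oxirane or ester is present yet, so the alkoxide formed is harmless.

Step 15
Reactants: 21 (1R,2R,6R)-6-[(3S)-3-hydroxy-6-methylhepta-1,5-dien-2-yl]-3-methylcyclohex-3-ene-1,2-diol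
Product: 22 (1R,2R,6R)-3-methyl-6-[(3S)-6-methyl-3-{[(2Z)-2-methylbut-2-enoyl]oxy}hepta-1,5-dien-2-yl]cyclohex-3-ene-1,2-diyl bis[(2Z)-2-methylbut-2-enoate]
Conditions: angelic acid, 2,4,6-trichlorobenzoyl chloride, Et3N, toluene, rt; then 21, toluene, 80 °C
Reagents that add atoms: angelic acid ((2Z)-2-methylbut-2-enoic acid), C/C=C(/C)C(=O)O
Why: Yamaguchi-type esterification through the mixed anhydride of angelic acid, run without a nucleophilic amine catalyst because such catalysts isomerise angelates to tiglates; heat and excess reagent should acylate all three secondary hydroxyls.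

Step 16
Reactants: 22 (1R,2R,6R)-3-methyl-6-[(3S)-6-methyl-3-{[(2Z)-2-methylbut-2-enoyl]oxy}hepta-1,5-dien-2-yl]cyclohex-3-ene-1,2-diyl bis[(2Z)-2-methylbut-2-enoate]
Product: 23 (1R,2R,6R)-6-[(3S)-4-[(2R)-3,3-dimethyloxiran-2-yl]-3-{[(2Z)-2-methylbut-2-enoyl]oxy}but-1-en-2-yl]-3-methylcyclohex-3-ene-1,2-diyl bis[(2Z)-2-methylbut-2-enoate]
Conditions: D-fructose-derived Shi ketone (0.3 equiv), KHSO5 (as 2KHSO5·KHSO4·K2SO4, 1.2 equiv), K2CO3, Bu4NHSO4, MeCN/CH2(OMe)2/aq. Na2B4O7 buffer, 0 °C
Reagents that add atoms: potassium peroxymonosulfate, [K+].[O-]S(=O)(=O)OO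
Why: Shi asymmetric epoxidation; the chiral dioxirane transfers oxygen through a spiro transition state to the most electron-rich and least hindered alkene, C10=C11, while the ring alkene is slowed by its allylic ester and the 1,1-disubstituted and enoate double bonds are poor substrates. For R–CH=CMe2 olefins this catalyst gives the (R)-oxirane, which is 10R.

Step 17
Reactants: 23 (1R,2R,6R)-6-[(3S)-4-[(2R)-3,3-dimethyloxiran-2-yl]-3-{[(2Z)-2-methylbut-2-enoyl]oxy}but-1-en-2-yl]-3-methylcyclohex-3-ene-1,2-diyl bis[(2Z)-2-methylbut-2-enoate]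
Product: 24 (1S,2S,3R,4R,6S)-4-[(3S)-4-[(2R)-3,3-dimethyloxiran-2-yl]-3-{[(2Z)-2-methylbut-2-enoyl]oxy}but-1-en-2-yl]-1-methyl-7-oxabicyclo[4.1.0]heptane-2,3-diyl bis[(2Z)-2-methylbut-2-enoate]
Conditions: L-fructose-derived enantiomer of the Shi ketone (0.5 equiv), KHSO5 (as 2KHSO5·KHSO4·K2SO4), K2CO3, Bu4NHSO4, MeCN/CH2(OMe)2/aq. Na2B4O7 buffer, 0 °C
Reagents that add atoms: potassium peroxymonosulfate, [K+].[O-]S(=O)(=O)OO
Why: Second Shi epoxidation with the enantiomeric ketone; for a 1-methylcyclohexene-type olefin its dioxirane attacks the face that gives the (3S,4S) oxirane, which is also the face anti to the C2 ester and the C6 chain, so catalyst and substrate preferences should reinforce each other. The remaining double bonds are far less nucleophilic.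

## Compound list

1 | naphthalen-2-ylmethanol | OCc1ccc2ccccc2c1 | starting material
2 | tert-butyl bromoacetate | BrCC(=O)OC(C)(C)C | starting material
3 | tert-butyl 2-(naphthalen-2-ylmethoxy)acetate | CC(C)(C)OC(=O)COCc1ccc2ccccc2c1 | intermediate
4 | propanoyl chloride | CCC(=O)Cl | starting material
5 | tert-butyl 2-(naphthalen-2-ylmethoxy)-3-oxopentanoate (racemic) | CCC(=O)C(OCc1ccc2ccccc2c1)C(=O)OC(C)(C)C | intermediate
6 | ethyl (E)-4-oxobut-2-enoate | CCOC(=O)/C=C/C=O | starting material
7 | 1-tert-butyl 4-ethyl (3S)-2-(naphthalen-2-ylmethoxy)-3-(2-oxoethyl)-2-propanoylbutanedioate (C2 epimers; not isolated) | CCOC(=O)[C@H](C(OCc1ccc2ccccc2c1)(C(=O)CC)C(=O)OC(C)(C)C)CC=O | intermediate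
8 | 1-tert-butyl 2-ethyl (2S)-5-methyl-1-(naphthalen-2-ylmethoxy)-6-oxocyclohex-4-ene-1,2-dicarboxylate (C1 epimers; not isolated) | CCOC(=O)[C@H]1CC=C(C)C(=O)C1(OCc1ccc2ccccc2c1)C(=O)OC(C)(C)C | intermediate
9 | ethyl (1S,6R)-4-methyl-6-(naphthalen-2-ylmethoxy)-5-oxocyclohex-3-ene-1-carboxylate | CCOC(=O)[C@H]1CC=C(C)C(=O)[C@@H]1OCc1ccc2ccccc2c1 | intermediate
10 | ethyl (1S,5R,6R)-5-hydroxy-4-methyl-6-(naphthalen-2-ylmethoxy)cyclohex-3-ene-1-carboxylate | CCOC(=O)[C@H]1CC=C(C)[C@@H](O)[C@@H]1OCc1ccc2ccccc2c1 | intermediate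
11 | ethyl (1S,5R,6R)-5-[(tert-butyldimethylsilyl)oxy]-4-methyl-6-(naphthalen-2-ylmethoxy)cyclohex-3-ene-1-carboxylate | CCOC(=O)[C@H]1CC=C(C)[C@@H](O[Si](C)(C)C(C)(C)C)[C@@H]1OCc1ccc2ccccc2c1 | intermediate
12 | (1S,5R,6R)-5-[(tert-butyldimethylsilyl)oxy]-N-methoxy-N,4-dimethyl-6-(naphthalen-2-ylmethoxy)cyclohex-3-ene-1-carboxamide | CON(C)C(=O)[C@H]1CC=C(C)[C@@H](O[Si](C)(C)C(C)(C)C)[C@@H]1OCc1ccc2ccccc2c1 | intermediate
13 | 1-[(1S,5R,6R)-5-[(tert-butyldimethylsilyl)oxy]-4-methyl-6-(naphthalen-2-ylmethoxy)cyclohex-3-en-1-yl]ethan-1-one | CC(=O)[C@H]1CC=C(C)[C@@H](O[Si](C)(C)C(C)(C)C)[C@@H]1OCc1ccc2ccccc2c1 | intermediate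
14 | 1-[(1S,5R,6R)-5-[(tert-butyldimethylsilyl)oxy]-4-methyl-6-(naphthalen-2-ylmethoxy)cyclohex-3-en-1-yl]ethenyl trifluoromethanesulfonate | C=C(OS(=O)(=O)C(F)(F)F)[C@H]1CC=C(C)[C@@H](O[Si](C)(C)C(C)(C)C)[C@@H]1OCc1ccc2ccccc2c1 | intermediate
15 | 4-methylpent-3-en-1-ol | CC(C)=CCCO | starting material
16 | 4-methylpent-3-enal | CC(C)=CCC=O | intermediate
17 | 2-[(1R,5R,6R)-5-[(tert-butyldimethylsilyl)oxy]-4-methyl-6-(naphthalen-2-ylmethoxy)cyclohex-3-en-1-yl]-6-methylhepta-1,5-dien-3-ol (both C3 epimers) | C=C(C(O)CC=C(C)C)[C@H]1CC=C(C)[C@@H](O[Si](C)(C)C(C)(C)C)[C@@H]1OCc1ccc2ccccc2c1 | intermediate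
18 | 2-[(1R,5R,6R)-5-[(tert-butyldimethylsilyl)oxy]-4-methyl-6-(naphthalen-2-ylmethoxy)cyclohex-3-en-1-yl]-6-methylhepta-1,5-dien-3-one | C=C(C(=O)CC=C(C)C)[C@H]1CC=C(C)[C@@H](O[Si](C)(C)C(C)(C)C)[C@@H]1OCc1ccc2ccccc2c1 | intermediate
19 | (3S)-2-[(1R,5R,6R)-5-[(tert-butyldimethylsilyl)oxy]-4-methyl-6-(naphthalen-2-ylmethoxy)cyclohex-3-en-1-yl]-6-methylhepta-1,5-dien-3-ol | C=C([C@H](CC=C(C)C)O)[C@H]1CC=C(C)[C@@H](O[Si](C)(C)C(C)(C)C)[C@@H]1OCc1ccc2ccccc2c1 | intermediate
20 | (1R,2R,6R)-2-[(tert-butyldimethylsilyl)oxy]-6-[(3S)-3-hydroxy-6-methylhepta-1,5-dien-2-yl]-3-methylcyclohex-3-en-1-ol | C=C([C@H](CC=C(C)C)O)[C@H]1CC=C(C)[C@@H](O[Si](C)(C)C(C)(C)C)[C@@H]1O | intermediate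
21 | (1R,2R,6R)-6-[(3S)-3-hydroxy-6-methylhepta-1,5-dien-2-yl]-3-methylcyclohex-3-ene-1,2-diol | C=C([C@H](CC=C(C)C)O)[C@H]1CC=C(C)[C@@H](O)[C@@H]1O | intermediate
22 | (1R,2R,6R)-3-methyl-6-[(3S)-6-methyl-3-{[(2Z)-2-methylbut-2-enoyl]oxy}hepta-1,5-dien-2-yl]cyclohex-3-ene-1,2-diyl bis[(2Z)-2-methylbut-2-enoate] | C=C([C@H](CC=C(C)C)OC(=O)/C(C)=C\C)[C@H]1CC=C(C)[C@@H](OC(=O)/C(C)=C\C)[C@@H]1OC(=O)/C(C)=C\C | intermediate
23 | (1R,2R,6R)-6-[(3S)-4-[(2R)-3,3-dimethyloxiran-2-yl]-3-{[(2Z)-2-methylbut-2-enoyl]oxy}but-1-en-2-yl]-3-methylcyclohex-3-ene-1,2-diyl bis[(2Z)-2-methylbut-2-enoate] | C=C([C@H](C[C@H]1OC1(C)C)OC(=O)/C(C)=C\C)[C@H]1CC=C(C)[C@@H](OC(=O)/C(C)=C\C)[C@@H]1OC(=O)/C(C)=C\C | intermediate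
24 | (1S,2S,3R,4R,6S)-4-[(3S)-4-[(2R)-3,3-dimethyloxiran-2-yl]-3-{[(2Z)-2-methylbut-2-enoyl]oxy}but-1-en-2-yl]-1-methyl-7-oxabicyclo[4.1.0]heptane-2,3-diyl bis[(2Z)-2-methylbut-2-enoate] (CNP0258231.1) | C=C([C@H](C[C@H]1OC1(C)C)OC(=O)/C(C)=C\C)[C@H]1C[C@@H]2O[C@]2(C)[C@@H](OC(=O)/C(C)=C\C)[C@@H]1OC(=O)/C(C)=C\C | target

## Step count and least certain steps

Total: 17 steps. Longest linear sequence: 16 steps (steps 1–8 and 10–17); step 9 is a one-step branch.

**Step 3 (key step).**
- What may go wrong: the conjugate addition may be slow, because the donor carbon carries an alkoxy group and becomes fully substituted, and a slow addition lets oligomerisation of the reactive enal compete. In the acid stage the naphthylmethyl ether may be lost, or the C1 ether may be eliminated with aromatisation of the ring.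
- Fallback: the oxygen is introduced after the annulation. It sets out from 6, which is combined under the same two-stage conditions with commercial tert-butyl 3-oxopentanoate (CCC(=O)CC(=O)OC(C)(C)C), the exact substrate class of the precedent. This should give ethyl (1S)-4-methyl-5-oxocyclohex-3-ene-1-carboxylate F1. Kinetic enolisation toward C1 with LiN(SiMe3)2 and trapping with Me3SiCl gives ethyl (1S)-4-methyl-5-[(trimethylsilyl)oxy]cyclohexa-3,5-diene-1-carboxylate F2. Rubottom oxidation with a peracid, anti to the C6 ester, gives ethyl (1S,6R)-6-hydroxy-4-methyl-5-oxocyclohex-3-ene-1-carboxylate F3. Acid-catalysed etherification with 2-naphthylmethyl trichloroacetimidate returns to 9.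

**Step 10.**
- What may go wrong: the chromium salts may isomerise the β,γ-unsaturated aldehyde or cause its self-condensation, and the hindered alkenyl metal may be protonated, which reduces the triflate to the alkene.
- Fallback: a stoichiometric, low-temperature organometallic addition. It sets out from 14, which is stannylated with Me3Sn–SnMe3, Pd(PPh3)4 (zerovalent palladium) and LiCl to trimethyl{1-[(1S,5R,6R)-5-[(tert-butyldimethylsilyl)oxy]-4-methyl-6-(naphthalen-2-ylmethoxy)cyclohex-3-en-1-yl]ethenyl}stannane F4. Tin–lithium exchange with MeLi at −78 °C, transmetallation to CeCl3 and addition to 16 return to 17.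

**Step 12.**
- What may go wrong: facial discrimination may be poor if the catalyst does not distinguish the branched alkenyl flank from the allylic methylene flank strongly enough, and the skipped dienone may isomerise or suffer conjugate reduction.
- Fallback: it omits steps 11 and 12 and sets out from 17. The epimers are separated; the (3S)-epimer is 19. The other epimer, (3R)-2-[(1R,5R,6R)-5-[(tert-butyldimethylsilyl)oxy]-4-methyl-6-(naphthalen-2-ylmethoxy)cyclohex-3-en-1-yl]-6-methylhepta-1,5-dien-3-ol F5, is inverted by a Mitsunobu reaction with 4-nitrobenzoic acid. This gives (3S)-2-[(1R,5R,6R)-5-[(tert-butyldimethylsilyl)oxy]-4-methyl-6-(naphthalen-2-ylmethoxy)cyclohex-3-en-1-yl]-6-methylhepta-1,5-dien-3-yl 4-nitrobenzoate F6, and methanolysis with K2CO3 returns to 19.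

**Step 15.**
- What may go wrong: the activated angeloyl species may isomerise to the tigloyl (E) form during the slow acylation of the hindered C2 hydroxyl, and the acylation may stop at a diester.
- Fallback: the Z-alkene is built after acylation. It sets out from 21, which is esterified (carbodiimide, DMAP) with 2-[bis(2,2,2-trifluoroethoxy)phosphoryl]propanoic acid to (1R,2R,6R)-3-methyl-6-[(3S)-6-methyl-3-({2-[bis(2,2,2-trifluoroethoxy)phosphoryl]propanoyl}oxy)hepta-1,5-dien-2-yl]cyclohex-3-ene-1,2-diyl bis{2-[bis(2,2,2-trifluoroethoxy)phosphoryl]propanoate} F7. A threefold Still–Gennari olefination with acetaldehyde (KN(SiMe3)2, 18-crown-6, −78 °C) returns to 22.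

**Step 17.**
- What may go wrong: the ring alkene, deactivated by the allylic ester and crowded, may react slowly, and facial selectivity may be poor if the substrate does not fit the spiro transition state. The long exposure at pH 10 may also hydrolyse an ester.
- Fallback: steric shielding by a C2 silyl ether. It sets out from 20, which is acylated at C1 and C8 as in step 15 to (1R,2R,6R)-2-[(tert-butyldimethylsilyl)oxy]-3-methyl-6-[(3S)-6-methyl-3-{[(2Z)-2-methylbut-2-enoyl]oxy}hepta-1,5-dien-2-yl]cyclohex-3-en-1-yl (2Z)-2-methylbut-2-enoate F8. Epoxidation as in step 16 gives (1R,2R,6R)-2-[(tert-butyldimethylsilyl)oxy]-6-[(3S)-4-[(2R)-3,3-dimethyloxiran-2-yl]-3-{[(2Z)-2-methylbut-2-enoyl]oxy}but-1-en-2-yl]-3-methylcyclohex-3-en-1-yl (2Z)-2-methylbut-2-enoate F9. A buffered peracid (mCPBA, NaHCO3) should then attack anti to the bulky silyloxy group and give (1S,2S,3R,4R,6S)-2-[(tert-butyldimethylsilyl)oxy]-4-[(3S)-4-[(2R)-3,3-dimethyloxiran-2-yl]-3-{[(2Z)-2-methylbut-2-enoyl]oxy}but-1-en-2-yl]-1-methyl-7-oxabicyclo[4.1.0]heptan-3-yl (2Z)-2-methylbut-2-enoate F10. Acetic acid-buffered Bu4NF gives (1R,2S,3R,4R,6S)-4-[(3S)-4-[(2R)-3,3-dimethyloxiran-2-yl]-3-{[(2Z)-2-methylbut-2-enoyl]oxy}but-1-en-2-yl]-2-hydroxy-1-methyl-7-oxabicyclo[4.1.0]heptan-3-yl (2Z)-2-methylbut-2-enoate F11, and angeloylation of the C2 hydroxyl returns to 24.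

## Further compounds

F1 | step 3 | ethyl (1S)-4-methyl-5-oxocyclohex-3-ene-1-carboxylate | CCOC(=O)[C@H]1CC=C(C)C(=O)C1
F2 | step 3 | ethyl (1S)-4-methyl-5-[(trimethylsilyl)oxy]cyclohexa-3,5-diene-1-carboxylate | CCOC(=O)[C@H]1CC=C(C)C(O[Si](C)(C)C)=C1
F3 | step 3 | ethyl (1S,6R)-6-hydroxy-4-methyl-5-oxocyclohex-3-ene-1-carboxylate | CCOC(=O)[C@H]1CC=C(C)C(=O)[C@@H]1O
F4 | step 10 | trimethyl{1-[(1S,5R,6R)-5-[(tert-butyldimethylsilyl)oxy]-4-methyl-6-(naphthalen-2-ylmethoxy)cyclohex-3-en-1-yl]ethenyl}stannane | C=C([Sn](C)(C)C)[C@H]1CC=C(C)[C@@H](O[Si](C)(C)C(C)(C)C)[C@@H]1OCc1ccc2ccccc2c1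
F5 | step 12 | (3R)-2-[(1R,5R,6R)-5-[(tert-butyldimethylsilyl)oxy]-4-methyl-6-(naphthalen-2-ylmethoxy)cyclohex-3-en-1-yl]-6-methylhepta-1,5-dien-3-ol | C=C([C@@H](CC=C(C)C)O)[C@H]1CC=C(C)[C@@H](O[Si](C)(C)C(C)(C)C)[C@@H]1OCc1ccc2ccccc2c1
F6 | step 12 | (3S)-2-[(1R,5R,6R)-5-[(tert-butyldimethylsilyl)oxy]-4-methyl-6-(naphthalen-2-ylmethoxy)cyclohex-3-en-1-yl]-6-methylhepta-1,5-dien-3-yl 4-nitrobenzoate | C=C([C@H](CC=C(C)C)OC(=O)c1ccc(cc1)[N+](=O)[O-])[C@H]1CC=C(C)[C@@H](O[Si](C)(C)C(C)(C)C)[C@@H]1OCc1ccc2ccccc2c1
F7 | step 15 | (1R,2R,6R)-3-methyl-6-[(3S)-6-methyl-3-({2-[bis(2,2,2-trifluoroethoxy)phosphoryl]propanoyl}oxy)hepta-1,5-dien-2-yl]cyclohex-3-ene-1,2-diyl bis{2-[bis(2,2,2-trifluoroethoxy)phosphoryl]propanoate} (epimers at the phosphonate carbons) | C=C([C@H](CC=C(C)C)OC(=O)C(C)P(=O)(OCC(F)(F)F)OCC(F)(F)F)[C@H]1CC=C(C)[C@@H](OC(=O)C(C)P(=O)(OCC(F)(F)F)OCC(F)(F)F)[C@@H]1OC(=O)C(C)P(=O)(OCC(F)(F)F)OCC(F)(F)F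
F8 | step 17 | (1R,2R,6R)-2-[(tert-butyldimethylsilyl)oxy]-3-methyl-6-[(3S)-6-methyl-3-{[(2Z)-2-methylbut-2-enoyl]oxy}hepta-1,5-dien-2-yl]cyclohex-3-en-1-yl (2Z)-2-methylbut-2-enoate | C=C([C@H](CC=C(C)C)OC(=O)/C(C)=C\C)[C@H]1CC=C(C)[C@@H](O[Si](C)(C)C(C)(C)C)[C@@H]1OC(=O)/C(C)=C\C
F9 | step 17 | (1R,2R,6R)-2-[(tert-butyldimethylsilyl)oxy]-6-[(3S)-4-[(2R)-3,3-dimethyloxiran-2-yl]-3-{[(2Z)-2-methylbut-2-enoyl]oxy}but-1-en-2-yl]-3-methylcyclohex-3-en-1-yl (2Z)-2-methylbut-2-enoate | C=C([C@H](C[C@H]1OC1(C)C)OC(=O)/C(C)=C\C)[C@H]1CC=C(C)[C@@H](O[Si](C)(C)C(C)(C)C)[C@@H]1OC(=O)/C(C)=C\C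
F10 | step 17 | (1S,2S,3R,4R,6S)-2-[(tert-butyldimethylsilyl)oxy]-4-[(3S)-4-[(2R)-3,3-dimethyloxiran-2-yl]-3-{[(2Z)-2-methylbut-2-enoyl]oxy}but-1-en-2-yl]-1-methyl-7-oxabicyclo[4.1.0]heptan-3-yl (2Z)-2-methylbut-2-enoate | C=C([C@H](C[C@H]1OC1(C)C)OC(=O)/C(C)=C\C)[C@H]1C[C@@H]2O[C@]2(C)[C@@H](O[Si](C)(C)C(C)(C)C)[C@@H]1OC(=O)/C(C)=C\C
F11 | step 17 | (1R,2S,3R,4R,6S)-4-[(3S)-4-[(2R)-3,3-dimethyloxiran-2-yl]-3-{[(2Z)-2-methylbut-2-enoyl]oxy}but-1-en-2-yl]-2-hydroxy-1-methyl-7-oxabicyclo[4.1.0]heptan-3-yl (2Z)-2-methylbut-2-enoate | C=C([C@H](C[C@H]1OC1(C)C)OC(=O)/C(C)=C\C)[C@H]1C[C@@H]2O[C@]2(C)[C@@H](O)[C@@H]1OC(=O)/C(C)=C\C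
A1 | alternative 1 | (1E)-1-[(4R,5R)-2,2-dimethyl-5-(prop-1-en-2-yl)-1,3-dioxolan-4-yl]-6-methylhepta-1,5-dien-3-one | C=C(C)[C@H]1OC(C)(C)O[C@@H]1/C=C/C(=O)CC=C(C)C
A2 | alternative 1 | 2-[(1R)-1-[(4R,5R)-2,2-dimethyl-5-(prop-1-en-2-yl)-1,3-dioxolan-4-yl]but-3-en-1-yl]-6-methylhepta-1,5-dien-3-one | C=C(C)[C@H]1OC(C)(C)O[C@@H]1[C@H](CC=C)C(=C)C(=O)CC=C(C)C
A3 | alternative 2 | 3-methylfuran | Cc1ccoc1
A4 | alternative 2 | (4S)-4-hydroxy-7-methylocta-1,6-dien-3-one | C=CC(=O)[C@H](CC=C(C)C)O
A5 | alternative 2 | (2S)-2-hydroxy-5-methyl-1-[(1S,2S,4S)-5-methyl-7-oxabicyclo[2.2.1]hept-5-en-2-yl]hex-4-en-1-one (endo adduct) | O=C([C@H](CC=C(C)C)O)[C@H]1C[C@@H]2O[C@H]1C=C2C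
A6 | alternative 3 | (2R,3R,5S)-2,5-bis[(tert-butyldimethylsilyl)oxy]-3-[(2Z)-3-iodobut-2-en-1-yl]-8-methyl-4-methylidenenon-7-enal | C=C([C@H](CC=C(C)C)O[Si](C)(C)C(C)(C)C)[C@@H](C/C=C(/C)I)[C@@H](O[Si](C)(C)C(C)(C)C)C=O
A7 | alternative 3 | (1R,5R,6R)-6-[(tert-butyldimethylsilyl)oxy]-5-[(3S)-3-[(tert-butyldimethylsilyl)oxy]-6-methylhepta-1,5-dien-2-yl]-2-methylcyclohex-2-en-1-ol | C=C([C@H](CC=C(C)C)O[Si](C)(C)C(C)(C)C)[C@H]1CC=C(C)[C@@H](O)[C@@H]1O[Si](C)(C)C(C)(C)C
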